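- The reading comes at 50 s, and grey, red and blue differ in temperature.

    substrate + partner ⇌ target (K1 = 12 /M, k1 = 0.11 /M/s, Ea1 = 55.0 kJ/mol, ΔH1 = −21.0 kJ/mol)
    substrate + partner ⇌ isomer of the product (K2 = 8.4 /M, k2 = 0.014 /M/s, Ea2 = 44.0 kJ/mol, ΔH2 = −33.0 kJ/mol)
    solid reagent ⇌ partner, rate k3*(cs3 - [partner]) while solid is left; crystals form when [partner] > cs3 (cs3 = 0.18 M, k3 = 0.037 /s)
    (constants at 25 °C)

| flask | substrate | solid reagent | temperature | time |
|---|---|---|---|---|
| grey | 0.29 M | 0.870 M | 45 °C | 50 s |
| red | 0.29 M | 0.870 M | 65 °C | 50 s |
| blue | 0.29 M | 0.870 M | 25 °C | 50 s |

- solid reagent is a solid; its amount is given per volume of the solution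
- at 25 °C the constants are as listed, elsewhere as the activation energies and enthalpies make them
- at the start none of the solid reagent is in solution

* which flask leads in amount of target, in percent of the substrate charged ("all alike" within 1.5 percentage points) (grey / red / blue / all alike)
* how much target is there at the end, in percent of the substrate charged: grey
* how much target is there at the end, in percent of the substrate charged: red
* how much target is there at the end, in percent of the substrate charged: blue

- The concentration that sets the order of the rate is the dissolved partner, [partner]: both steps from substrate are first order in it, it starts from none, and it is fed towards the solubility s = 0.18 M at the dissolution coefficient k3 = 0.037 /s times the gap between s and [partner], while both steps draw it off.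
- Two numbers seem to pull against each other: from blue to red the step to target speeds up 14 times, yet its equilibrium constant K falls from 12.0 /M to 4.41 /M.
- Taking K times s gives 0.793 for red and 2.16 for blue; we call this the resting ratio ρ, the target over substrate at which the step to target balances with partner at its solubility.
- Even with partner at s, the forward half-life of substrate by the step to target is 35.0 s in blue and 2.54 s in red.
- Red's half-life is far shorter than the reading time, so we expect red to keep up with whatever partner it has. Blue's is 35.0 s against 50 s, and with partner starting from none, we expect blue to lag behind its ρ. That clears up the two numbers: red has the faster step and the lower ρ, blue the slower step and the higher ρ.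
- By our own reckoning, partner with none consumed reaches 0.152 M at the reading, so red's ratio stays under 0.668, which puts its target under 40.0 % of the substrate charged. Our hand reckoning stops there.
- The forecast puts grey in the lead, with 36 % there, 29.4 % in red and 27 % in blue, and says of red that “step 1 is effectively at equilibrium”.
- The simulation gives grey in the lead, with 34.9 % there, 28.8 % in red and 27.4 % in blue.
- These flasks have not come to rest at the reading. Red then holds target over substrate of 0.468 with partner at 0.109 M, where K times that partner gives 0.481. By 500 s red's partner reads 0.180 M and its ratio 0.793, against ρ of 0.793. In blue at 500 s the ratio reads 2.22, against ρ of 2.16. Target by then stands at 43.4 % in grey, 37.7 % in red and 52.9 % in blue, which has moved ahead of grey.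

The constants used here were chosen freely.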